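**Plan**

1. Retrosynthesis: the acid comes from its methyl ester, and the C1–ethyl bond from an enol triflate of a C1 ketone. The cyclopentane is opened at C8=C9 (ring-closing metathesis), C6–C7 (branched allylation) and C5–C9 (conjugate addition). The arm alkene comes from a Wittig reaction on a C4 aldehyde, and C4–C(arm) plus C3–C(phenyl) from a dearomatising trans-addition to an anisaldehyde imine–Cr(CO)3 complex.
2. Enabling feature: with the six-membered ring numbered C1(Et)=C2–C3(Ph)–C4(quaternary)–C5–C6 (cyclopentane: C7 on C6, C8, C9 on C5), the ring is a para-substituted benzaldehyde in disguise. C4 is the ipso carbon, C3 the ortho carbon that takes phenyl, and the para oxygen marks C1.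
3. Forward order: arene → cyclohexadiene (step 3) → cyclohexenone → C4 substituents completed (ethyl from formyl, arm from allyl) → C5 and C6 appendages → cyclopentene by metathesis → saturation and deoxygenation → C1 ethyl → acid.
4. Stereochemistry: C3 from the chiral ligand on PhLi; C4 from metal-mediated trans delivery of allyl; C5 from cuprate attack anti to phenyl; C6 from alkylation anti to C5; C7 from the chiral iridium catalyst; C9 from hydroxyl-directed hydrogenation; arm geometry from the stabilised ylide.
5. Two design choices: the arm is carried as plain allyl and rebuilt by isomerisation, ozonolysis and Wittig olefination, because an ester-bearing allyl arm would need a 1,3-hydrogen shift that places the quaternary carbon cis to a methyl group, which is not a dependable equilibrium. C7 is carried as CH2OH because hydrogen must enter C9 on the face that holds the C7 substituent, and an undirected hydrogenation would do the opposite.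

Key step: step 3

Assumption: for the two ligand-controlled steps (3 and 11) the ligand antipode is assigned by analogy with the usual sense of induction of these systems; if the first run shows the opposite sense, the mirror-image ligand, equally available, is used.

**Route**

Step 1
Reactants: 1 4-methoxybenzaldehyde; 2 cyclohexylamine
Product: 3 (E)-N-(4-methoxybenzylidene)cyclohexanamine
Conditions: toluene, 4 Å molecular sieves, 20 °C
Reagents that add atoms: none
Why: Condensation of an aldehyde with a primary amine to the (E)-aldimine, driven by removal of water (imine formation); no stereocentre is formed.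

Step 2
Reactants: 3 (E)-N-(4-methoxybenzylidene)cyclohexanamine; 4 chromium hexacarbonyl
Product: 5 tricarbonyl[η6-(E)-N-(4-methoxybenzylidene)cyclohexanamine]chromium
Conditions: Cr(CO)6, Bu2O/THF (10:1), reflux, argon, dark
Reagents that add atoms: none
Why: Thermal arene–Cr(CO)3 complexation by ligand exchange with Cr(CO)6, which the electron-rich anisole ring undergoes readily and the imine tolerates; the complex keeps a mirror plane, so its two ortho carbons are enantiotopic and no stereocentre is fixed yet.

Step 3
Reactants: 5 tricarbonylchromium complex of the imine; 6 phenyllithium; 7 allyl bromide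
Product: 10 (1S,6S)-4-methoxy-6-phenyl-1-(prop-2-en-1-yl)cyclohexa-2,4-diene-1-carbaldehyde, via lithium cyclohexadienyl tricarbonylchromate 8 (not isolated), via allylated diene imine 9 (not isolated)
Conditions: PhLi, (S,S)-1,2-dimethoxy-1,2-diphenylethane, toluene, −78 °C; then allyl bromide, CO (4 bar), THF, −78 → 20 °C; then AcOH/NaOAc buffer (pH 5), THF/H2O, 0 °C
Reagents that add atoms: water, O
Why: PhLi, held in a chiral chelate by the C2-symmetric diether, is steered by N–Li coordination to one enantiotopic ortho carbon (C3, also meta to the methoxy group) and adds on the face opposite chromium, giving the anionic η5-cyclohexadienyl complex 8. Allyl bromide then alkylates chromium, and reductive elimination delivers the allyl group from the metal face to the ipso carbon C4, the dienyl terminus that carries the azaenolate; CO displaces the Cr(CO)3 fragment and buffered hydrolysis unmasks the aldehyde while the dienol ether should stay intact. The closest known reaction type is the sequential organolithium/allyl or propargyl halide trans-addition across an arene double bond in tricarbonylchromium complexes of benzaldehyde imines and aryl oxazolines, including its enantioselective variant with chiral diether or diamine ligands. No ring is closed. C3 is set by the ligand-controlled choice between the enantiotopic ortho carbons together with exo attack, and C4 by the endo migration from chromium, which forces allyl trans and formyl cis to phenyl. The step needs ortho rather than meta or para attack, one ortho carbon rather than the other, and ipso rather than C2 trapping; these are secured by the imine nitrogen, the chiral ligand and the azaenolate character of C4, respectively.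

Step 4
Reactants: 10 (1S,6S)-4-methoxy-6-phenyl-1-(prop-2-en-1-yl)cyclohexa-2,4-diene-1-carbaldehyde; 11 methyltriphenylphosphonium bromide
Product: 13 (4S,5S)-4-ethenyl-5-phenyl-4-(prop-2-en-1-yl)cyclohex-2-en-1-one, via vinyl dienol ether 12 (not isolated)
Conditions: Ph3PCH3Br, KN(SiMe3)2, THF, −78 → 0 °C; then 1 M HCl, THF, 20 °C
Reagents that add atoms: water, O
Why: Wittig methylenation of the non-enolisable aldehyde, followed in the same flask by acid hydrolysis of the dienol ether, which is protonated at C2 and therefore gives the conjugated enone directly; the aldehyde is olefinated before the ketone is unmasked so that no carbonyl competes, and neither stereocentre is touched.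

Step 5
Reactants: 13 (4S,5S)-4-ethenyl-5-phenyl-4-(prop-2-en-1-yl)cyclohex-2-en-1-one
Product: 14 (4R,5S)-4-ethenyl-5-phenyl-4-[(1E)-prop-1-en-1-yl]cyclohex-2-en-1-one
Conditions: [Ir(cod)(PMePh2)2]PF6 (2 mol%, activated with H2, then degassed), THF, 20 °C
Reagents that add atoms: none
Why: One-position alkene isomerisation by a cationic iridium hydride (allyl to (E)-propenyl), thermodynamically driven from the monosubstituted to the trans-disubstituted alkene; the vinyl group has no allylic hydrogen and cannot move.

Step 6
Reactants: 14 (4R,5S)-4-ethenyl-5-phenyl-4-[(1E)-prop-1-en-1-yl]cyclohex-2-en-1-one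
Product: 15 (4R,5S)-4-ethyl-5-phenyl-4-[(1E)-prop-1-en-1-yl]cyclohex-2-en-1-one
Conditions: H2 (1 atm, one equivalent taken up), RhCl(PPh3)3 (5 mol%), toluene/EtOH, 20 °C
Reagents that add atoms: none
Why: Homogeneous hydrogenation with RhCl(PPh3)3, which should reduce the unconjugated monosubstituted vinyl group much faster than the (E)-1,2-disubstituted propenyl group or the conjugated ring alkene, both of which sit next to the quaternary carbon; the formyl-derived carbon thus becomes the ethyl group cis to phenyl.

Step 7
Reactants: 15 (4R,5S)-4-ethyl-5-phenyl-4-[(1E)-prop-1-en-1-yl]cyclohex-2-en-1-one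
Product: 16 (1R,6S)-1-ethyl-4-oxo-6-phenylcyclohex-2-ene-1-carbaldehyde
Conditions: O3, CH2Cl2, −78 °C (Sudan red 7B as end-point indicator); then PPh3, −78 → 20 °C
Reagents that add atoms: ozone, [O-][O+]=O
Why: Ozonolysis with reductive work-up, in which the electron-rich propenyl group is consumed orders of magnitude faster than the conjugated ring alkene (protected further by the indicator dye); the quaternary aldehyde cannot epimerise.

Step 8
Reactants: 16 (1R,6S)-1-ethyl-4-oxo-6-phenylcyclohex-2-ene-1-carbaldehyde; 17 methyl 2-(triphenyl-λ5-phosphanylidene)propanoate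
Product: 18 methyl (2E)-3-[(1S,6S)-1-ethyl-4-oxo-6-phenylcyclohex-2-en-1-yl]-2-methylprop-2-enoate
Conditions: toluene, 100 °C
Reagents that add atoms: none
Why: Wittig olefination with an α-methyl stabilised ylide, which reacts with the hindered aldehyde but not with the enone carbonyl and gives the (E)-trisubstituted enoate under kinetic control, so the arm geometry is fixed without any equilibration.

Step 9
Reactants: 18 methyl (2E)-3-[(1S,6S)-1-ethyl-4-oxo-6-phenylcyclohex-2-en-1-yl]-2-methylprop-2-enoate; 19 isopropenylmagnesium bromide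
Product: 20 methyl (2E)-3-[1-ethyl-6-phenyl-2-(prop-1-en-2-yl)-4-(trimethylsilyloxy)cyclohex-3-en-1-yl]-2-methylprop-2-enoate (isopropenyl at C5 trans to phenyl and cis to the arm)
Conditions: CH2=C(CH3)MgBr, CuBr·SMe2 (20 mol%), Me3SiCl, HMPA, THF, −78 → −40 °C; Et3N, pentane work-up
Reagents that add atoms: chlorotrimethylsilane, C[Si](C)(C)Cl
Why: Copper-catalysed conjugate addition of a Grignard reagent, accelerated and trapped by Me3SiCl; C5 is set by axial attack on the half-chair that keeps the C3 phenyl group equatorial, i.e. anti to phenyl and to the C4 ethyl group and syn to the arm, while the β-branched enoate of the arm is inert to the cuprate.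

Step 10
Reactants: 21 (2E)-but-2-ene-1,4-diol
Product: 22 (2E)-but-2-ene-1,4-diyl dimethyl dicarbonate
Conditions: ClCO2Me, pyridine, CH2Cl2, 0 °C
Reagents that add atoms: methyl chloroformate, COC(=O)Cl
Why: Acylation of both hydroxyl groups with a chloroformate (carbonate formation) to give the allylic electrophile; no stereocentre.

Step 11
Reactants: 20 trimethylsilyl enol ether; 22 (2E)-but-2-ene-1,4-diyl dimethyl dicarbonate
Product: 24 methyl (2E)-3-[1-ethyl-3-(1-hydroxybut-3-en-2-yl)-4-oxo-6-phenyl-2-(prop-1-en-2-yl)cyclohexyl]-2-methylprop-2-enoate (C5/C6 trans; side-chain carbon C7 of R configuration), via methyl carbonate of the alcohol 23 (not isolated)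
Conditions: [Ir(cod)Cl]2 (2 mol%), (S)-binaphthol-derived N,N-bis[(S)-1-phenylethyl]phosphoramidite (4 mol%), CsF, ZnF2 (0.5 equiv), DME, 50 °C; then K2CO3 (cat.), MeOH, 20 °C
Reagents that add atoms: none
Why: Iridium-catalysed allylic alkylation of a fluoride-activated silyl enol ether at the substituted terminus of the allyl–iridium intermediate, in which C7 is set by the chiral phosphoramidite catalyst and C6 by approach of the electrophile anti to the C5 isopropenyl group (trans-2,3-disubstitution); the remaining non-allylic carbonate is then removed by base-catalysed methanolysis.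

Step 12
Reactants: 24 diene alcohol
Product: 25 methyl (2E)-3-[4-ethyl-1-(hydroxymethyl)-3-methyl-7-oxo-5-phenyl-3a,4,5,6,7,7a-hexahydro-1H-inden-4-yl]-2-methylprop-2-enoate (trans ring fusion, C8=C9 alkene)
Conditions: second-generation Grubbs catalyst RuCl2(=CHPh)(PCy3)(H2IMes) (5 mol%), toluene, 80 °C
Reagents that add atoms: none
Why: Ring-closing metathesis of the trans-disposed isopropenyl and vinyl groups (five-membered ring, trisubstituted alkene, ethene lost) through the chair that holds both appendages equatorial; the enoate of the arm lies on the face opposite C7 and is too hindered to engage, and no stereocentre changes.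

Step 13
Reactants: 25 bicyclic homoallylic alcohol
Product: 26 methyl (2E)-3-[4-ethyl-1-(hydroxymethyl)-3-methyl-7-oxo-5-phenyloctahydro-1H-inden-4-yl]-2-methylprop-2-enoate (C9 methyl trans to the C7 hydroxymethyl group)
Conditions: H2 (1 atm), [Ir(cod)(PCy3)(py)]PF6 (10 mol%), CH2Cl2, 0 → 20 °C
Reagents that add atoms: none
Why: Hydroxyl-directed hydrogenation with a cationic iridium catalyst, in which the homoallylic OH on C7 binds the metal and both hydrogens are delivered to the C8=C9 face that carries the hydroxymethyl group, so the C9 methyl ends trans to it and syn to the C4 arm; the hindered, electron-poor enoate is not bound and should survive.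

Step 14
Reactants: 26 saturated hydroxymethyl ketone
Product: 27 methyl (2E)-3-[4-ethyl-1-(iodomethyl)-3-methyl-7-oxo-5-phenyloctahydro-1H-inden-4-yl]-2-methylprop-2-enoate
Conditions: I2, PPh3, imidazole, CH2Cl2, 0 → 20 °C
Reagents that add atoms: iodine, II
Why: Appel-type iodination of the primary alcohol, an SN2 displacement of the oxyphosphonium group at CH2 that leaves C7 untouched.

Step 15
Reactants: 27 primary iodide
Product: 28 methyl (2E)-3-[4-ethyl-1,3-dimethyl-7-oxo-5-phenyloctahydro-1H-inden-4-yl]-2-methylprop-2-enoate (all six stereocentres as in the target)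
Conditions: Bu3SnH, AIBN (cat.), toluene, 80 °C
Reagents that add atoms: none
Why: Radical chain dehalogenation with a tin hydride, which turns CH2I into the C7 methyl group without affecting the ketone or the enoate; the primary radical has no fast cyclisation or fragmentation channel.

Step 16
Reactants: 28 bicyclic ketone
Product: 29 methyl (2E)-3-[4-ethyl-1,3-dimethyl-5-phenyl-7-(trifluoromethanesulfonyloxy)-2,3,3a,4,5,7a-hexahydro-1H-inden-4-yl]-2-methylprop-2-enoate
Conditions: KN(SiMe3)2, THF, −78 °C; then PhNTf2, −78 → 0 °C
Reagents that add atoms: N-phenylbis(trifluoromethanesulfonimide), O=S(=O)(N(c1ccccc1)S(=O)(=O)C(F)(F)F)C(F)(F)F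
Why: Kinetic deprotonation at the less substituted α-carbon (the C2 methylene rather than the hindered C6 methine) followed by O-triflation of the enolate, giving the C1=C2 enol triflate regioselectively and leaving the C6 stereocentre intact.

Step 17
Reactants: 29 enol triflate; 30 ethylmagnesium bromide
Product: 31 methyl (2E)-3-[(1R,3R,3aR,4S,5S,7aR)-4,7-diethyl-1,3-dimethyl-5-phenyl-2,3,3a,4,5,7a-hexahydro-1H-inden-4-yl]-2-methylprop-2-enoate
Conditions: EtMgBr, Fe(acac)3 (5 mol%), THF/NMP, −30 °C
Reagents that add atoms: none
Why: Iron-catalysed cross-coupling of an alkenyl triflate with an alkyl Grignard reagent (Kumada-type), which is fast at low temperature, tolerates the ester and is not troubled by β-hydride elimination of the ethyl group.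

Step 18
Reactants: 31 methyl ester
Product: 32 (2E)-3-[(1R,3R,3aR,4S,5S,7aR)-4,7-diethyl-1,3-dimethyl-5-phenyl-2,3,3a,4,5,7a-hexahydro-1H-inden-4-yl]-2-methylprop-2-enoic acid
Conditions: LiOH, THF/MeOH/H2O, 50 °C; then 1 M HCl
Reagents that add atoms: lithium hydroxide, [Li+].[OH-]
Why: Saponification of the hindered methyl ester with hydroxide at slightly elevated temperature followed by acidification; no stereocentre or alkene is affected.

**Compound list**

1 | 4-methoxybenzaldehyde | COc1ccc(C=O)cc1 | starting material
2 | cyclohexylamine | NC1CCCCC1 | starting material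
3 | (E)-N-(4-methoxybenzylidene)cyclohexanamine | COc1ccc(/C=N/C2CCCCC2)cc1 | intermediate
4 | chromium hexacarbonyl | [Cr].[C-]#[O+].[C-]#[O+].[C-]#[O+].[C-]#[O+].[C-]#[O+].[C-]#[O+] | starting material
5 | tricarbonyl[η6-(E)-N-(4-methoxybenzylidene)cyclohexanamine]chromium | COc1ccc(/C=N/C2CCCCC2)cc1.[Cr].[C-]#[O+].[C-]#[O+].[C-]#[O+] | intermediate
6 | phenyllithium | [Li]c1ccccc1 | starting material
7 | allyl bromide | C=CCBr | starting material
8 | lithium salt of the anionic η5-cyclohexadienyl Cr(CO)3 adduct (phenyl exo at C3), not isolated | [Li+].COC1=C[C@@H](c2ccccc2)C(=C[N-]C2CCCCC2)C=C1.[Cr].[C-]#[O+].[C-]#[O+].[C-]#[O+] | intermediate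
9 | N-cyclohexyl imine of 10 (allyl trans to phenyl), not isolated | COC1=C[C@@H](c2ccccc2)[C@@](CC=C)(/C=N/C2CCCCC2)C=C1 | intermediate
10 | (1S,6S)-4-methoxy-6-phenyl-1-(prop-2-en-1-yl)cyclohexa-2,4-diene-1-carbaldehyde (formyl cis, allyl trans to phenyl) | COC1=C[C@@H](c2ccccc2)[C@@](CC=C)(C=O)C=C1 | intermediate
11 | methyltriphenylphosphonium bromide | C[P+](c1ccccc1)(c1ccccc1)c1ccccc1.[Br-] | starting material
12 | 5-ethenyl-2-methoxy-6-phenyl-5-(prop-2-en-1-yl)cyclohexa-1,3-diene (vinyl cis to phenyl), not isolated | COC1=C[C@@H](c2ccccc2)[C@@](CC=C)(C=C)C=C1 | intermediate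
13 | (4S,5S)-4-ethenyl-5-phenyl-4-(prop-2-en-1-yl)cyclohex-2-en-1-one | O=C1C[C@@H](c2ccccc2)[C@@](CC=C)(C=C)C=C1 | intermediate
14 | (4R,5S)-4-ethenyl-5-phenyl-4-[(1E)-prop-1-en-1-yl]cyclohex-2-en-1-one | O=C1C[C@@H](c2ccccc2)[C@@](/C=C/C)(C=C)C=C1 | intermediate
15 | (4R,5S)-4-ethyl-5-phenyl-4-[(1E)-prop-1-en-1-yl]cyclohex-2-en-1-one | O=C1C[C@@H](c2ccccc2)[C@@](/C=C/C)(CC)C=C1 | intermediate
16 | (1R,6S)-1-ethyl-4-oxo-6-phenylcyclohex-2-ene-1-carbaldehyde | O=C1C[C@@H](c2ccccc2)[C@@](C=O)(CC)C=C1 | intermediate
17 | methyl 2-(triphenyl-λ5-phosphanylidene)propanoate | COC(=O)C(C)=P(c1ccccc1)(c1ccccc1)c1ccccc1 | starting material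
18 | methyl (2E)-3-[(1S,6S)-1-ethyl-4-oxo-6-phenylcyclohex-2-en-1-yl]-2-methylprop-2-enoate | O=C1C[C@@H](c2ccccc2)[C@@](/C=C(\C)C(=O)OC)(CC)C=C1 | intermediate
19 | isopropenylmagnesium bromide | C=C(C)[Mg]Br | starting material
20 | trimethylsilyl enol ether of the C5-isopropenyl ketone (isopropenyl trans to phenyl, cis to the arm) | C[Si](C)(C)OC1=C[C@@H](C(C)=C)[C@](/C=C(\C)C(=O)OC)(CC)[C@H](c2ccccc2)C1 | intermediate
21 | (2E)-but-2-ene-1,4-diol | OC/C=C/CO | starting material
22 | (2E)-but-2-ene-1,4-diyl dimethyl dicarbonate | COC(=O)OC/C=C/COC(=O)OC | intermediate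
23 | methyl carbonate of alcohol 24, not isolated | O=C1C[C@@H](c2ccccc2)[C@@](/C=C(\C)C(=O)OC)(CC)[C@H](C(C)=C)[C@H]1[C@H](COC(=O)OC)C=C | intermediate
24 | methyl (2E)-3-[1-ethyl-3-(1-hydroxybut-3-en-2-yl)-4-oxo-6-phenyl-2-(prop-1-en-2-yl)cyclohexyl]-2-methylprop-2-enoate (C5/C6 trans, C7 R) | O=C1C[C@@H](c2ccccc2)[C@@](/C=C(\C)C(=O)OC)(CC)[C@H](C(C)=C)[C@H]1[C@H](CO)C=C | intermediate
25 | trans-fused cyclopentene: methyl (2E)-3-[4-ethyl-1-(hydroxymethyl)-3-methyl-7-oxo-5-phenyl-3a,4,5,6,7,7a-hexahydro-1H-inden-4-yl]-2-methylprop-2-enoate | O=C1C[C@@H](c2ccccc2)[C@@](/C=C(\C)C(=O)OC)(CC)[C@H]2[C@H]1[C@H](CO)C=C2C | intermediate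
26 | methyl (2E)-3-[4-ethyl-1-(hydroxymethyl)-3-methyl-7-oxo-5-phenyloctahydro-1H-inden-4-yl]-2-methylprop-2-enoate (C9 methyl trans to CH2OH) | O=C1C[C@@H](c2ccccc2)[C@@](/C=C(\C)C(=O)OC)(CC)[C@H]2[C@H]1[C@H](CO)C[C@H]2C | intermediate
27 | iodomethyl analogue of 26 | O=C1C[C@@H](c2ccccc2)[C@@](/C=C(\C)C(=O)OC)(CC)[C@H]2[C@H]1[C@H](CI)C[C@H]2C | intermediate
28 | methyl (2E)-3-[4-ethyl-1,3-dimethyl-7-oxo-5-phenyloctahydro-1H-inden-4-yl]-2-methylprop-2-enoate (stereocentres as in the target) | O=C1C[C@@H](c2ccccc2)[C@@](/C=C(\C)C(=O)OC)(CC)[C@H]2[C@H]1[C@H](C)C[C@H]2C | intermediate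
29 | C1=C2 enol triflate of 28 | O=S(=O)(OC1=C[C@@H](c2ccccc2)[C@@](/C=C(\C)C(=O)OC)(CC)[C@H]2[C@H]1[C@H](C)C[C@H]2C)C(F)(F)F | intermediate
30 | ethylmagnesium bromide | CC[Mg]Br | starting material
31 | methyl ester of the target | CCC1=C[C@@H](c2ccccc2)[C@@](/C=C(\C)C(=O)OC)(CC)[C@H]2[C@H]1[C@H](C)C[C@H]2C | intermediate
32 | (2E)-3-[(1R,3R,3aR,4S,5S,7aR)-4,7-diethyl-1,3-dimethyl-5-phenyl-2,3,3a,4,5,7a-hexahydro-1H-inden-4-yl]-2-methylprop-2-enoic acid | CCC1=C[C@@H](c2ccccc2)[C@@](/C=C(\C)C(=O)O)(CC)[C@H]2[C@H]1[C@H](C)C[C@H]2C | target

**Step count**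

Total step count: 18 (17 in the main line plus step 10 for the allylic dicarbonate).
Longest linear sequence: 17 steps (steps 1–9 and 11–18, from 4-methoxybenzaldehyde).

**Steps most likely to fail**

Step 3. The external ligand may not differentiate the enantiotopic ortho carbons well enough, or addition to the electron-rich ring may be sluggish, and the dienol ether may be partly lost during imine hydrolysis. Fallback by auxiliary control, setting out from 1: condensation with (S)-1-methoxy-3-methylbutan-2-amine should give the chiral imine F1, and complexation with Cr(CO)6 its tricarbonylchromium complex F2. PhLi without external ligand should add under chelation control by the ether oxygen to give the diastereomerically enriched anionic adduct F3, and allyl bromide under CO the allylated diene imine F4. The same buffered hydrolysis releases the auxiliary and returns the route at 10. The mirror-image amine would be used if the induction has the opposite sense.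

Step 11. Capture of the allyl–iridium intermediate by the very hindered enolate may be slow, the branched-to-linear ratio may erode, or catalyst and substrate may be mismatched in facial preference. Fallback by stereospecific rhodium-catalysed allylic alkylation, setting out from 20 and commercially available (S)-but-3-ene-1,2-diol: the diol is silylated at the primary hydroxyl (t-BuMe2SiCl, imidazole) to the silyl ether F5 and converted (ClCO2Me, pyridine) into the secondary methyl carbonate F6. Compound 20 is cleaved with MeLi to the lithium enolate F7, transmetallated with CuI to the copper enolate F8 and alkylated with F6 under RhCl(PPh3)3/P(OMe)3. This catalyst substitutes at the carbon that bore the leaving group with overall retention, so C7 comes from the chiral pool. The resulting silyl ether F9 is desilylated with HF·pyridine and the route is rejoined at 24.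

Step 13. Facial control may be lost if the hydroxyl group is tied up as the cyclic hemiketal with the C1 ketone, and the enoate of the arm may be partly saturated.

**Further compounds**

F1 | step 3 | (S,E)-1-methoxy-N-(4-methoxybenzylidene)-3-methylbutan-2-amine | COc1ccc(/C=N/[C@H](COC)C(C)C)cc1
F2 | step 3 | tricarbonylchromium complex of F1 | COc1ccc(/C=N/[C@H](COC)C(C)C)cc1.[Cr].[C-]#[O+].[C-]#[O+].[C-]#[O+]
F3 | step 3 | lithium salt of the anionic η5-cyclohexadienyl Cr(CO)3 adduct of F2 | [Li+].COC1=C[C@@H](c2ccccc2)C(=C[N-][C@H](COC)C(C)C)C=C1.[Cr].[C-]#[O+].[C-]#[O+].[C-]#[O+]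
F4 | step 3 | allylated diene imine carrying the auxiliary | COC1=C[C@@H](c2ccccc2)[C@@](CC=C)(/C=N/[C@H](COC)C(C)C)C=C1
F5 | step 11 | (S)-1-[(tert-butyldimethylsilyl)oxy]but-3-en-2-ol | C=C[C@H](O)CO[Si](C)(C)C(C)(C)C
F6 | step 11 | (S)-1-[(tert-butyldimethylsilyl)oxy]but-3-en-2-yl methyl carbonate | COC(=O)O[C@H](CO[Si](C)(C)C(C)(C)C)C=C
F7 | step 11 | lithium enolate from 20 | [Li+].[O-]C1=C[C@@H](C(C)=C)[C@](/C=C(\C)C(=O)OC)(CC)[C@H](c2ccccc2)C1
F8 | step 11 | copper enolate from F7 | [Cu]OC1=C[C@@H](C(C)=C)[C@](/C=C(\C)C(=O)OC)(CC)[C@H](c2ccccc2)C1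
F9 | step 11 | tert-butyldimethylsilyl ether of 24 | O=C1C[C@@H](c2ccccc2)[C@@](/C=C(\C)C(=O)OC)(CC)[C@H](C(C)=C)[C@H]1[C@H](CO[Si](C)(C)C(C)(C)C)C=C
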